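**Plan**

- Retrosynthesis: the two Si–O bonds at O5 and O7 are cut last (fluoride-labile TIPS ethers); ring C is then cut at C3–C4 and at O1–C2.
- Enabling feature: C3 (bearing ring B) and C2–H are the α- and carbonyl carbons of an arylacetaldehyde. In its morpholine enamine C3 is nucleophilic and C2 is a latent electrophile. C4, C4a, C8a and O1 come from a ring A salicyloyl chloride in which the future O1 is the only acetate.
- Ring A: commercial 2-methoxyresorcinol is silylated, borylated at the C–H para to OMe, oxidised to the symmetric phenol, ortho-formylated, acetylated, oxidised to the acid and converted to the chloride.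
- Ring B: tyrosol is O-prenylated, oxidised to the arylacetaldehyde and condensed with morpholine.
- Forward order: rings A and B are bought; ring C arises in one flask (C3–C4 by acylation, then O1–C2 by addition–elimination); desilylation ends the route.
- Stereochemistry: the target has no stereocentre; the E enamine double bond becomes the C2=C3 bond of the pyranone.

Key step: step 11

Assumption: the two enaminone intermediates of the key step are drawn with morpholine trans to the aroyl group (E); such push–pull alkenes isomerise easily and the geometry has no bearing on the ring closure. Fallback intermediates that carry stereocentres would be racemic diastereomer mixtures and are drawn without configuration.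

**Route**

Step 1
Reactants: 1 2-methoxyresorcinol (2-methoxybenzene-1,3-diol)
Product: 2 2-methoxy-1,3-bis(triisopropylsilyloxy)benzene
Conditions: TIPSCl, imidazole, DMF, rt to 40 °C
Reagents that add atoms: triisopropylsilyl chloride, CC(C)[Si](Cl)(C(C)C)C(C)C
Why: Silylation of phenols with a silyl chloride and imidazole in DMF is general, and the TIPS ethers should survive every later step yet fall to fluoride without harm to a prenyl ether.

Step 2
Reactants: 2 2-methoxy-1,3-bis(triisopropylsilyloxy)benzene
Product: 3 2-[4-methoxy-3,5-bis(triisopropylsilyloxy)phenyl]-4,4,5,5-tetramethyl-1,3,2-dioxaborolane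
Conditions: B2pin2 (1 equiv), [Ir(OMe)(cod)]2 (cat.), 4,4'-di-tert-butyl-2,2'-bipyridine (cat.), THF, 80 °C
Reagents that add atoms: bis(pinacolato)diboron, CC1(C)OB(OC1(C)C)B1OC(C)(C)C(C)(C)O1
Why: Iridium-catalysed aromatic C–H borylation is governed by sterics, and the C–H para to the methoxy group is the only one without an ortho substituent, so boron should enter there alone.

Step 3
Reactants: 3 2-[4-methoxy-3,5-bis(triisopropylsilyloxy)phenyl]-4,4,5,5-tetramethyl-1,3,2-dioxaborolane
Product: 4 4-methoxy-3,5-bis(triisopropylsilyloxy)phenol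
Conditions: 30% aq. H2O2, NaHCO3, THF/H2O, 0 °C to rt
Reagents that add atoms: hydrogen peroxide, OO
Why: Oxidation of an arylboronate to a phenol by hydroperoxide (1,2-aryl shift from boron to oxygen) is standard, and the weakly basic medium should spare the aryl silyl ethers.

Step 4
Reactants: 4 4-methoxy-3,5-bis(triisopropylsilyloxy)phenol
Product: 5 2-hydroxy-5-methoxy-4,6-bis(triisopropylsilyloxy)benzaldehyde
Conditions: MgCl2, Et3N, (CH2O)n, MeCN, reflux
Reagents that add atoms: paraformaldehyde (formaldehyde), C=O
Why: In the magnesium-mediated ortho-formylation (Casnati–Skattebøl) the magnesium phenoxide delivers formaldehyde only to an ortho carbon, the two ortho positions are equivalent by symmetry, and a second formaldehyde oxidises the salicyl alkoxide to the aldehyde.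

Step 5
Reactants: 5 2-hydroxy-5-methoxy-4,6-bis(triisopropylsilyloxy)benzaldehyde
Product: 6 2-formyl-4-methoxy-3,5-bis(triisopropylsilyloxy)phenyl acetate
Conditions: Ac2O, Et3N, DMAP (cat.), CH2Cl2, 0 °C to rt
Reagents that add atoms: acetic anhydride, CC(=O)OC(C)=O
Why: DMAP-catalysed acetylation of the phenol is routine and marks the future O1 as the only ester oxygen on ring A.

Step 6
Reactants: 6 2-formyl-4-methoxy-3,5-bis(triisopropylsilyloxy)phenyl acetate
Product: 7 2-acetoxy-5-methoxy-4,6-bis(triisopropylsilyloxy)benzoic acid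
Conditions: NaClO2, NaH2PO4, 2-methyl-2-butene, t-BuOH/THF/H2O, 0 °C to rt
Reagents that add atoms: sodium chlorite, [Na+].[O-]Cl=O
Why: The Pinnick oxidation converts hindered aryl aldehydes to acids in a buffered medium that leaves aryl acetate and silyl ethers intact, while 2-methyl-2-butene traps HOCl before it can chlorinate the electron-rich ring.

Step 7
Reactants: 7 2-acetoxy-5-methoxy-4,6-bis(triisopropylsilyloxy)benzoic acid
Product: 8 2-acetoxy-5-methoxy-4,6-bis(triisopropylsilyloxy)benzoyl chloride
Conditions: (COCl)2, DMF (cat.), CH2Cl2, 0 °C to rt; evaporate, use crude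
Reagents that add atoms: oxalyl chloride, O=C(Cl)C(Cl)=O
Why: Acid chloride formation through the Vilsmeier-type chloroiminium salt is standard for O-acetylsalicylic acids, and the gaseous by-products allow the crude chloride to be used directly.

Step 8
Reactants: 9 tyrosol; 10 prenyl bromide
Product: 11 2-[4-(3-methylbut-2-enyloxy)phenyl]ethanol
Conditions: K2CO3, acetone, reflux
Reagents that add atoms: none
Why: In this Williamson etherification K2CO3 deprotonates only the phenol, so SN2 attack on the primary allylic bromide should give the aryl prenyl ether and leave the aliphatic alcohol free.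

Step 9
Reactants: 11 2-[4-(3-methylbut-2-enyloxy)phenyl]ethanol
Product: 12 [4-(3-methylbut-2-enyloxy)phenyl]acetaldehyde
Conditions: Dess–Martin periodinane, CH2Cl2, 0 °C to rt
Reagents that add atoms: none
Why: The Dess–Martin oxidation stops at the aldehyde under non-aqueous, nearly neutral conditions that suit an enolisable arylacetaldehyde and do not touch the prenyl ether.

Step 10
Reactants: 12 [4-(3-methylbut-2-enyloxy)phenyl]acetaldehyde; 13 morpholine
Product: 14 4-{(E)-2-[4-(3-methylbut-2-enyloxy)phenyl]vinyl}morpholine
Conditions: 4 Å molecular sieves, toluene, rt; filter, evaporate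
Reagents that add atoms: none
Why: Enamine formation by condensation of an aldehyde with a secondary amine under removal of water is classical, and conjugation with ring B should favour the E styrene-type enamine.

Step 11
Reactants: 8 2-acetoxy-5-methoxy-4,6-bis(triisopropylsilyloxy)benzoyl chloride; 14 4-{(E)-2-[4-(3-methylbut-2-enyloxy)phenyl]vinyl}morpholine
Product: 17 6-methoxy-3-[4-(3-methylbut-2-enyloxy)phenyl]-5,7-bis(triisopropylsilyloxy)chromen-4-one, via acetoxy enaminone 15 (not isolated), via hydroxy enaminone 16 (not isolated)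
Conditions: Et3N, CH2Cl2, 0 °C to rt; then MeOH, K2CO3 (cat.), rt; then AcOH, 40 °C
Reagents that add atoms: none
Why: The nucleophilic β-carbon of enamine 14 (the future C3, bearing ring B) attacks aroyl chloride 8 and Et3N takes up HCl, giving vinylogous amide 15 with the new C3–C4 bond; this is the classical C-acylation of an enamine by an aroyl chloride, used here with an O-acetylsalicyloyl chloride as in the known enamine route to chromones. Catalytic K2CO3 in methanol then transesterifies only the aryl acetate, unmasking the C8a phenol of 16. In the mildly acidic finish this oxygen adds to C2, the iminium-like β-carbon of the enaminone, in a 6-endo-trig oxa-Michael closure of ring C (O1–C2), and the resulting 2-morpholinochromanone eliminates morpholine to give the pyranone. No stereocentre is formed, and the E geometry of the enamine disappears into the C2=C3 bond. The step needs C- rather than N-acylation, which the reversibility of N-acylation and the conjugated β-carbon should favour. It also needs ring closure through the C8a oxygen alone, which is secured because only that oxygen is an acetate, while the C5 and C7 oxygens stay TIPS ethers that resist brief carbonate methanolysis and sit meta to the liberated phenoxide, so no silyl shift is possible.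

Step 12
Reactants: 17 5,7-bis-TIPS ether of the target
Product: 18 5,7-dihydroxy-6-methoxy-3-[4-(3-methylbut-2-enyloxy)phenyl]chromen-4-one
Conditions: Bu4NF, AcOH, THF, 0 °C to rt
Reagents that add atoms: none
Why: Fluoride-mediated desilylation is driven by the strong Si–F bond, acetic acid buffers the phenoxides, and neither the aryl prenyl ether nor the pyranone should react.

**Compound list**

1 | 2-methoxyresorcinol (2-methoxybenzene-1,3-diol) | COc1c(O)cccc1O | starting material
2 | 2-methoxy-1,3-bis(triisopropylsilyloxy)benzene | COc1c(O[Si](C(C)C)(C(C)C)C(C)C)cccc1O[Si](C(C)C)(C(C)C)C(C)C | intermediate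
3 | 2-[4-methoxy-3,5-bis(triisopropylsilyloxy)phenyl]-4,4,5,5-tetramethyl-1,3,2-dioxaborolane | COc1c(O[Si](C(C)C)(C(C)C)C(C)C)cc(B2OC(C)(C)C(C)(C)O2)cc1O[Si](C(C)C)(C(C)C)C(C)C | intermediate
4 | 4-methoxy-3,5-bis(triisopropylsilyloxy)phenol | COc1c(O[Si](C(C)C)(C(C)C)C(C)C)cc(O)cc1O[Si](C(C)C)(C(C)C)C(C)C | intermediate
5 | 2-hydroxy-5-methoxy-4,6-bis(triisopropylsilyloxy)benzaldehyde | COc1c(O[Si](C(C)C)(C(C)C)C(C)C)cc(O)c(C=O)c1O[Si](C(C)C)(C(C)C)C(C)C | intermediate
6 | 2-formyl-4-methoxy-3,5-bis(triisopropylsilyloxy)phenyl acetate | COc1c(O[Si](C(C)C)(C(C)C)C(C)C)cc(OC(C)=O)c(C=O)c1O[Si](C(C)C)(C(C)C)C(C)C | intermediate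
7 | 2-acetoxy-5-methoxy-4,6-bis(triisopropylsilyloxy)benzoic acid | COc1c(O[Si](C(C)C)(C(C)C)C(C)C)cc(OC(C)=O)c(C(=O)O)c1O[Si](C(C)C)(C(C)C)C(C)C | intermediate
8 | 2-acetoxy-5-methoxy-4,6-bis(triisopropylsilyloxy)benzoyl chloride | CC(=O)Oc1cc(O[Si](C(C)C)(C(C)C)C(C)C)c(OC)c(O[Si](C(C)C)(C(C)C)C(C)C)c1C(Cl)=O | intermediate
9 | tyrosol (2-(4-hydroxyphenyl)ethanol) | OCCc1ccc(O)cc1 | starting material
10 | prenyl bromide (1-bromo-3-methylbut-2-ene) | CC(C)=CCBr | starting material
11 | 2-[4-(3-methylbut-2-enyloxy)phenyl]ethanol | CC(C)=CCOc1ccc(CCO)cc1 | intermediate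
12 | [4-(3-methylbut-2-enyloxy)phenyl]acetaldehyde | CC(C)=CCOc1ccc(CC=O)cc1 | intermediate
13 | morpholine | C1COCCN1 | starting material
14 | 4-{(E)-2-[4-(3-methylbut-2-enyloxy)phenyl]vinyl}morpholine | CC(C)=CCOc1ccc(/C=C/N2CCOCC2)cc1 | intermediate
15 | acetoxy enaminone: 4-methoxy-2-{(2E)-2-[4-(3-methylbut-2-enyloxy)phenyl]-3-(morpholin-4-yl)prop-2-enoyl}-3,5-bis(triisopropylsilyloxy)phenyl acetate | CC(=O)Oc1cc(O[Si](C(C)C)(C(C)C)C(C)C)c(OC)c(O[Si](C(C)C)(C(C)C)C(C)C)c1C(=O)/C(c1ccc(OCC=C(C)C)cc1)=C/N1CCOCC1 | intermediate (not isolated)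
16 | hydroxy enaminone: (2E)-1-[2-hydroxy-5-methoxy-4,6-bis(triisopropylsilyloxy)phenyl]-2-[4-(3-methylbut-2-enyloxy)phenyl]-3-(morpholin-4-yl)prop-2-en-1-one | Oc1cc(O[Si](C(C)C)(C(C)C)C(C)C)c(OC)c(O[Si](C(C)C)(C(C)C)C(C)C)c1C(=O)/C(c1ccc(OCC=C(C)C)cc1)=C/N1CCOCC1 | intermediate (not isolated)
17 | 6-methoxy-3-[4-(3-methylbut-2-enyloxy)phenyl]-5,7-bis(triisopropylsilyloxy)chromen-4-one | COc1c(O[Si](C(C)C)(C(C)C)C(C)C)cc2occ(-c3ccc(OCC=C(C)C)cc3)c(=O)c2c1O[Si](C(C)C)(C(C)C)C(C)C | intermediate
18 | 5,7-dihydroxy-6-methoxy-3-[4-(3-methylbut-2-enyloxy)phenyl]chromen-4-one | COc1c(O)cc2occ(-c3ccc(OCC=C(C)C)cc3)c(=O)c2c1O | target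

**Step count**

Total step count: 12 steps.
Longest linear sequence: 9 steps (steps 1–7, 11 and 12, from 2-methoxyresorcinol); the ring B branch is 3 steps (steps 8–10).

**Steps most likely to fail**

1. Step 11. The enamine may attack the doubly ortho-substituted aroyl chloride only slowly, so that N-acylation, acetyl transfer to the amine or enamine hydrolysis take over. Premature loss of the C5 silyl group before ring closure would also erode the regiocontrol. Fallback: the approach changes from acylation to an aldol-type condensation at the aldehyde oxidation level, setting out from salicylaldehyde 5 and enamine 14 and bypassing steps 5–7. Warming the two in toluene (rt to 60 °C) should give 6-methoxy-2-(morpholin-4-yl)-3-[4-(3-methylbut-2-enyloxy)phenyl]-5,7-bis(triisopropylsilyloxy)chroman-4-ol F1, by C3–C4 bond formation at the aldehyde and capture of the iminium carbon by the phenol. Oxidation of the benzylic alcohol (Dess–Martin periodinane, NaHCO3, CH2Cl2) should give the 2-morpholinochroman-4-one F2, which is not isolated; it should lose morpholine on exposure to AcOH or silica gel and return to the route at 17.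

2. Step 4. Electrophilic attack at an ortho carbon flanked by a bulky silyloxy group may be sluggish, and prolonged heating with MgCl2 and Et3N could strip a silyl group and open the way to over-formylation. Fallback: the formyl carbon is brought in by halogen–metal exchange, setting out from phenol 4. NBS in CH2Cl2 (−78 to 0 °C) should give 2-bromo-4-methoxy-3,5-bis(triisopropylsilyloxy)phenol F3. Deprotonation with MeLi and bromine–lithium exchange with t-BuLi in THF at −78 °C should give the lithium 2-lithiophenoxide F4, which is kept cold to avoid an oxygen-to-carbon silyl shift. Quenching with DMF and aqueous work-up returns to the route at 5.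

3. Step 9. The arylacetaldehyde may enolise, self-condense or oxidise in air during isolation, so that little clean aldehyde reaches the enamine formation. Fallback: the enamine is built by olefination so that no free arylacetaldehyde is handled, setting out from prenyl bromide 10. Alkylation of commercial 4-hydroxybenzaldehyde (K2CO3, acetone) should give 4-(3-methylbut-2-enyloxy)benzaldehyde F5. Horner–Wittig addition of lithiated diphenyl(morpholin-4-ylmethyl)phosphine oxide (n-BuLi, THF, −78 °C) should give 2-(diphenylphosphoryl)-1-[4-(3-methylbut-2-enyloxy)phenyl]-2-(morpholin-4-yl)ethanol F6. Elimination with KOt-Bu in THF should give the enamine, which should settle to the E isomer, returning to the route at 14.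

**Further compounds**

F1 | step 11 | 6-methoxy-2-(morpholin-4-yl)-3-[4-(3-methylbut-2-enyloxy)phenyl]-5,7-bis(triisopropylsilyloxy)chroman-4-ol (diastereomer mixture) | COc1c(O[Si](C(C)C)(C(C)C)C(C)C)cc2OC(N3CCOCC3)C(c3ccc(OCC=C(C)C)cc3)C(O)c2c1O[Si](C(C)C)(C(C)C)C(C)C
F2 | step 11 | 6-methoxy-2-(morpholin-4-yl)-3-[4-(3-methylbut-2-enyloxy)phenyl]-5,7-bis(triisopropylsilyloxy)chroman-4-one (diastereomer mixture, not isolated) | COc1c(O[Si](C(C)C)(C(C)C)C(C)C)cc2OC(N3CCOCC3)C(c3ccc(OCC=C(C)C)cc3)C(=O)c2c1O[Si](C(C)C)(C(C)C)C(C)C
F3 | step 4 | 2-bromo-4-methoxy-3,5-bis(triisopropylsilyloxy)phenol | COc1c(O[Si](C(C)C)(C(C)C)C(C)C)cc(O)c(Br)c1O[Si](C(C)C)(C(C)C)C(C)C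
F4 | step 4 | lithium 2-lithio-4-methoxy-3,5-bis(triisopropylsilyloxy)phenoxide (not isolated) | COc1c(O[Si](C(C)C)(C(C)C)C(C)C)cc(O[Li])c([Li])c1O[Si](C(C)C)(C(C)C)C(C)C
F5 | step 9 | 4-(3-methylbut-2-enyloxy)benzaldehyde | CC(C)=CCOc1ccc(C=O)cc1
F6 | step 9 | 2-(diphenylphosphoryl)-1-[4-(3-methylbut-2-enyloxy)phenyl]-2-(morpholin-4-yl)ethanol (diastereomer mixture) | CC(C)=CCOc1ccc(C(O)C(N2CCOCC2)P(=O)(c2ccccc2)c2ccccc2)cc1
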